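(All constants are assumed; the run is a simulation.)

I expected a leftover of electrophile in this flask, and I set out to size it.

electrophile 0.40 M; free base 0.120 M; protonated nucleophile 0.600 M; time 25 min

    nucleophile + acid set free ⇌ protonated nucleophile, settled at all times (K1 = 21000 M⁻¹)
    acid set free + free base ⇌ idle adduct, settled at all times (K2 = 1700 M⁻¹)
    electrophile + nucleophile → acid set free + target (k3 = 2.1 M⁻¹ min⁻¹)
    acid set free + target → side product (k4 = 0.082 M⁻¹ min⁻¹)
    acid set free + free base ⇌ salt of the base, settled at all times (K5 = 7000 M⁻¹)

* part of the electrophile that has reacted at 25 min
* share of the unused nucleophile that is free and not bound as protonated nucleophile, at 25 min

- what is said of acid set free includes idle adduct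
- run time (flask): 25 min

The nucleophile was charged protonated, so the free base had to release it. Each free base that took an acid gave one free nucleophile. Each turnover then used one nucleophile and set free one acid, and that acid bound a second nucleophile. So a turnover cost two. That gave my stall line, 15.0 %: the part of the electrophile reacted when free nucleophile meets free acid, which is the free base charged over 2 times the electrophile charged. The nucleophile's half-life by the step to target alone, with the other concentrations as charged, was 0.83 min, shorter than the run, so I expected the flask to reach the line early.

Past the line, free nucleophile times free acid stayed at protonated nucleophile over its constant. Each turnover past the line drew its nucleophile from protonated nucleophile, so it added two free acids. The square of the free acid therefore grew as 4 times the rate constant, electrophile, protonated nucleophile and time, over that constant, and I counted the whole run as that time. I set up three rows.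

First row, the line: free acid taken as nil, 15.0 % reacted.

Second row, the values at the line held for the whole run: electrophile 0.340 M, protonated nucleophile 0.540 M, free acid 0.0428 M, 20.4 % reacted.

Third row, the end values of that row: electrophile 0.319 M, protonated nucleophile 0.519 M, free acid 0.0406 M, 20.1 % reacted.

Reading down, the creep added 5.4 percentage points to the line. The means of the two curves lay between the last two rows, which differed by 0.30 points, so replacing each curve by a mean cost little. I kept the third row, and its free share, one over the constant times free acid, was 0.117 %.

The forecast stood a little apart from me, at 19.7 % and 0.145 %, holding that “the fast reaction stalls at about 15% conversion within a few minutes”.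

The flask gave 19.6 % and 0.136 %, and its free acid at 25.0 min was 0.0351 M, below my 0.0406 M. The target held 14.1 % at 2.50 min, just under the line of 15.0 %, and at the end 80 % of the electrophile was left over, with 0.33 % of the free base, the limiting reagent. At 25.0 min the path to target gave the nucleophile a half-life of 1.0 min, while the electrophile's was far longer, 7.8 h. With 0.10 M of electrophile, the neighbour flask had a stall line of 60.0 % and reached 60.5 %.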